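## Retrosynthetic overview

1. In the target the aryl, methyl, allyl and methoxy groups all lie on one face. H-5, H-3 and H-2 are therefore delivered last, anti to the allyl group: H-5 by kinetic enolate protonation, H-3 and H-2 by ionic hydrogenation of the 2,3-didehydro compound.
2. The 2,3-didehydro compound (quaternary C3a and the six-membered ring) comes from an enantioselective 1,2-shift. A spiro[4.4] 2-aryl-furanium ion enlarges its cyclopentanone to the cyclohexenone as C4 moves from C7a to C3a.
3. The spiro ion comes from 2,5-dimethoxylation of a tetrasubstituted furan, followed by closure of its methyl ketone side chain onto C7a. The side chain is attached by Friedel–Crafts/Michael addition to 3-methoxybut-3-en-2-one.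
4. The furan is made in one pot from but-2-yn-1-ol, allylmagnesium chloride and 3,4,5-trimethoxybenzaldehyde. The aldehyde comes from p-cresol.
5. Ring order: furan (the O-ring), then the spiro cyclopentanone, then the cyclohexenone by ring expansion.

Atom labels C2 to C7a are those of the target benzofuranone throughout.

Assumption: the sense of induction of the new chiral-acid step cannot be predicted, so the catalyst antipode that gives (3aS)-19 is taken from a screen of both antipodes.

## Route

Step 1
Reactants: 1 p-cresol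
Product: 4 3,5-dibromo-4-hydroxybenzaldehyde, via 2,6-dibromo-4-methylphenol 2 (not isolated), via 2,6-dibromo-4-(dibromomethyl)phenol 3 (not isolated)
Conditions: Br2 (2 equiv), o-dichlorobenzene, 40 °C; Br2 (2 equiv), 150–160 °C; H2O, 100 °C
Reagents that add atoms: bromine BrBr; water O
Why: Phenol-directed electrophilic ortho,ortho-dibromination, thermal free-radical benzylic dibromination and hydrolysis of the benzal bromide form the established one-pot process for this aldehyde, and no stereocenter is involved.

Step 2
Reactants: 4 3,5-dibromo-4-hydroxybenzaldehyde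
Product: 6 3,4,5-trimethoxybenzaldehyde, via syringaldehyde sodium salt 5 (not isolated)
Conditions: NaOMe, CuCl (10 mol %), DMF/MeOH, 100 °C; distil off MeOH; Me2SO4, 50 °C
Reagents that add atoms: sodium methoxide C[O-].[Na+]; dimethyl sulfate COS(=O)(=O)OC
Why: Copper(I)-catalysed Ullmann-type methoxylation replaces both aryl bromides ortho to the phenolate, and the phenolate is then O-methylated in the same pot (Williamson ether synthesis), the aldehyde being inert to both.

Step 3
Reactants: 7 but-2-yn-1-ol; 8 allylmagnesium chloride; 6 3,4,5-trimethoxybenzaldehyde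
Product: 12 4-allyl-3-methyl-2-(3,4,5-trimethoxyphenyl)furan, via oxamagnesacycle 9 (not isolated), via (Z)-ene-1,4-diol magnesium salt 10 (not isolated), via (Z)-γ-hydroxy enone 11 (not isolated)
Conditions: 8 (2.3 equiv), CuI (5 mol %), THF, 0→40 °C; 6, 0 °C→rt; PhCHO (1.2 equiv), rt; 2 M HCl, rt
Reagents that add atoms: none
Why: Hydroxyl-directed anti-carbomagnesiation of the propargylic alkoxide puts allyl on the carbinol-side alkyne carbon and magnesium on the methyl-bearing carbon (chelate 9), Grignard addition to 6 gives the (Z)-ene-diolate, magnesium-Oppenauer hydride transfer to benzaldehyde oxidises it once (the lactolate that forms is shielded from a second oxidation), and acid dehydrates the cyclic hemiketal to the aromatic furan (Paal–Knorr-type closure), so the transient carbinol stereocenter does not matter.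

Step 4
Reactants: 13 butane-2,3-dione
Product: 15 3-methoxybut-3-en-2-one, via 3,3-dimethoxybutan-2-one 14 (not isolated)
Conditions: HC(OMe)3 (1.05 equiv), p-TsOH (1 mol %), MeOH, rt; then slow distillation, bath 130–150 °C
Reagents that add atoms: trimethyl orthoformate COC(OC)OC
Why: Acid-catalysed mono-ketalisation of the 1,2-diketone with the orthoformate, followed by thermal acid-catalysed loss of one methanol, is the standard preparation of this α-methoxy enone.

Step 5
Reactants: 12 4-allyl-3-methyl-2-(3,4,5-trimethoxyphenyl)furan; 15 3-methoxybut-3-en-2-one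
Product: 16 rac-4-[3-allyl-4-methyl-5-(3,4,5-trimethoxyphenyl)furan-2-yl]-3-methoxybutan-2-one
Conditions: Sc(OTf)3 (5 mol %), MeCN, 0 °C→rt
Reagents that add atoms: none
Why: The only free position of 12 is the nucleophilic furan α-carbon, which adds to the Sc(III)-chelated α-methoxy enone in a Friedel–Crafts-type Michael addition, and the C5 stereocenter formed on protonation is left racemic because it is reset in step 9.

Step 6
Reactants: 16 rac-4-[3-allyl-4-methyl-5-(3,4,5-trimethoxyphenyl)furan-2-yl]-3-methoxybutan-2-one
Product: 17 4-[3-allyl-2,5-dimethoxy-4-methyl-5-(3,4,5-trimethoxyphenyl)-2,5-dihydrofuran-2-yl]-3-methoxybutan-2-one (diastereomer mixture)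
Conditions: undivided cell, graphite anode, Pt cathode, Et4NOTs (0.1 M), 2,6-lutidine, MeOH, −10 °C, 2.2 F/mol
Reagents that add atoms: methanol CO
Why: Clauson-Kaas anodic 2,5-dimethoxylation takes place at the aryl-furan, by far the most easily oxidised π-system, so the terminal alkene, the ketone and the trimethoxyphenyl ring survive, and all new stereocenters are erased in step 7.

Step 7
Reactants: 17 4-[3-allyl-2,5-dimethoxy-4-methyl-5-(3,4,5-trimethoxyphenyl)-2,5-dihydrofuran-2-yl]-3-methoxybutan-2-one
Product: 19 (3aS)-3a-allyl-5-methoxy-3-methyl-2-(3,4,5-trimethoxyphenyl)-4,5-dihydro-1-benzofuran-6(3aH)-one (C5 epimers), via spiro[4.4] ketone 18 (not isolated)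
Conditions: confined chiral imidodiphosphorimidate (IDPi) Brønsted acid (5 mol %), 5 Å MS, toluene, −40→−20 °C; Et3N quench; product kept at or below 0 °C and used at once
Reagents that add atoms: none
Why: Proposed new method: the chiral acid ionises the two ketal C–OMe bonds in turn, the methyl-ketone enol closes onto the C7a oxocarbenium ion to give spiro ketone 18 (the carbon analogue of oxidative furan spiroketalisation), loss of the benzylic methoxide gives a 2-aryl-furanium ion whose charge sits on the allyl-bearing C3a next to the spiro centre, and the electron-richer ring CH2 (C4, not the α-keto C7) makes a suprafacial 1,2-shift from C7a to C3a that enlarges the cyclopentanone to the cyclohexenone, creates the quaternary carbon and, after loss of H+ at C7, leaves the vinylogous ester, rearomatisation being blocked by the allyl group; because the spiro closure is reversible, the ion-paired chiral anion selects the shift that leads to (3aS) (dynamic kinetic control); the closest known reaction types are the spiroindolenine-to-tetrahydrocarbazole 1,2-migration, the dienone–phenol and quinol–enedione shifts, and IDPi-catalysed Wagner–Meerwein ring expansions.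

Step 8
Reactants: 19 (3aS)-3a-allyl-5-methoxy-3-methyl-2-(3,4,5-trimethoxyphenyl)-4,5-dihydro-1-benzofuran-6(3aH)-one
Product: 20 (2R,3S,3aS)-3a-allyl-5-methoxy-3-methyl-2-(3,4,5-trimethoxyphenyl)-3,3a,4,5-tetrahydro-1-benzofuran-6(2H)-one (C5 epimers)
Conditions: Et3SiH (5 equiv), CF3CO2H/CH2Cl2 1:4, −30 °C; cold aq NaHCO3
Reagents that add atoms: none
Why: Ionic hydrogenation: the aryl enol ether is protonated at C3 and the resulting 2-aryl oxocarbenium ion takes hydride at C2, both from the face opposite the pseudo-axial allyl group (the hydride also anti to the new C3 methyl), which puts Me and Ar cis to each other and to the allyl group, while the terminal alkene and the far less basic vinylogous ester are not reduced at −30 °C.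

Step 9
Reactants: 20 (2R,3S,3aS)-3a-allyl-5-methoxy-3-methyl-2-(3,4,5-trimethoxyphenyl)-3,3a,4,5-tetrahydro-1-benzofuran-6(2H)-one
Product: 22 target (2R,3S,3aS,5R), via lithium dienolate 21 (not isolated)
Conditions: LDA (1.1 equiv), THF, −78 °C; AcOH (3 equiv) in THF, −78 °C; cold pH 7 buffer
Reagents that add atoms: none
Why: Kinetic α′-deprotonation of the vinylogous ester can only occur at C5, and the flat dienolate 21 is protonated irreversibly at −78 °C from the face opposite the pseudo-axial allyl group (kinetic enolate protonation), which places OMe cis to the allyl group as in the target and leaves C2, C3 and C3a untouched.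

## Compound list

1 | p-cresol | Cc1ccc(O)cc1 | starting material
2 | 2,6-dibromo-4-methylphenol | Cc1cc(Br)c(O)c(Br)c1 | intermediate
3 | 2,6-dibromo-4-(dibromomethyl)phenol | BrC(Br)c1cc(Br)c(O)c(Br)c1 | intermediate
4 | 3,5-dibromo-4-hydroxybenzaldehyde | O=Cc1cc(Br)c(O)c(Br)c1 | intermediate
5 | sodium 4-formyl-2,6-dimethoxyphenolate (syringaldehyde sodium salt) | COc1cc(C=O)cc(OC)c1[O-].[Na+] | intermediate
6 | 3,4,5-trimethoxybenzaldehyde | COc1cc(C=O)cc(OC)c1OC | intermediate
7 | but-2-yn-1-ol | CC#CCO | starting material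
8 | allylmagnesium chloride | C=CC[Mg]Cl | starting material
9 | 4-allyl-3-methyl-2,5-dihydro-1,2-oxamagnesole (chelated alkenylmagnesium alkoxide) | C=CCC1=C(C)[Mg]OC1 | intermediate
10 | (Z)-2-allyl-3-methyl-4-(3,4,5-trimethoxyphenyl)but-2-ene-1,4-diol (present as magnesium salt, carbinol racemic) | OC/C(CC=C)=C(\C(O)c1cc(OC)c(OC)c(OC)c1)C | intermediate
11 | (Z)-3-(hydroxymethyl)-2-methyl-1-(3,4,5-trimethoxyphenyl)hexa-2,5-dien-1-one | OC/C(CC=C)=C(\C(=O)c1cc(OC)c(OC)c(OC)c1)C | intermediate
12 | 4-allyl-3-methyl-2-(3,4,5-trimethoxyphenyl)furan | C=CCc1coc(-c2cc(OC)c(OC)c(OC)c2)c1C | intermediate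
13 | butane-2,3-dione | CC(=O)C(C)=O | starting material
14 | 3,3-dimethoxybutan-2-one | CC(=O)C(C)(OC)OC | intermediate
15 | 3-methoxybut-3-en-2-one | C=C(OC)C(C)=O | intermediate
16 | rac-4-[3-allyl-4-methyl-5-(3,4,5-trimethoxyphenyl)furan-2-yl]-3-methoxybutan-2-one | C=CCc1c(CC(OC)C(C)=O)oc(-c2cc(OC)c(OC)c(OC)c2)c1C | intermediate
17 | 4-[3-allyl-2,5-dimethoxy-4-methyl-5-(3,4,5-trimethoxyphenyl)-2,5-dihydrofuran-2-yl]-3-methoxybutan-2-one (all diastereomers) | C=CCC1=C(C)C(OC)(c2cc(OC)c(OC)c(OC)c2)OC1(OC)CC(OC)C(C)=O | intermediate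
18 | 4-allyl-2,8-dimethoxy-3-methyl-2-(3,4,5-trimethoxyphenyl)-1-oxaspiro[4.4]non-3-en-7-one (interconverting stereoisomers) | C=CCC1=C(C)C(OC)(c2cc(OC)c(OC)c(OC)c2)OC13CC(OC)C(=O)C3 | intermediate
19 | (3aS)-3a-allyl-5-methoxy-3-methyl-2-(3,4,5-trimethoxyphenyl)-4,5-dihydro-1-benzofuran-6(3aH)-one (C5 epimers) | C=CC[C@@]12CC(OC)C(=O)C=C1OC(c1cc(OC)c(OC)c(OC)c1)=C2C | intermediate
20 | (2R,3S,3aS)-3a-allyl-5-methoxy-3-methyl-2-(3,4,5-trimethoxyphenyl)-3,3a,4,5-tetrahydro-1-benzofuran-6(2H)-one (C5 epimers) | C=CC[C@@]12CC(OC)C(=O)C=C1O[C@@H](c1cc(OC)c(OC)c(OC)c1)[C@H]2C | intermediate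
21 | lithium C5–C6 dienolate of 20 | [Li+].C=CC[C@@]12CC(OC)=C([O-])C=C1O[C@@H](c1cc(OC)c(OC)c(OC)c1)[C@H]2C | intermediate
22 | target, (2R,3S,3aS,5R) | C=CC[C@@]12C[C@@H](OC)C(=O)C=C1O[C@@H](c1cc(OC)c(OC)c(OC)c1)[C@H]2C | target

## Step count and risks

Total step count: 9. Longest linear sequence: 8 (steps 1, 2, 3, 5, 6, 7, 8, 9).

**Step 7 (the proposed new step).**
- The oxidised furan may lose a proton from the furfuryl CH2 and rearomatise to a 2-alkenylfuran.
- The cascade may stall before the shift.
- The enantiomeric excess may be low.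
- Fallback, known chemistry only: it sets out from 6 (and uses 15) and comes back at 20.
  - Brown (Z)-crotylboration of 6 gives syn-(1R,2S)-2-methyl-1-(3,4,5-trimethoxyphenyl)but-3-en-1-ol F1. The reagent is made from cis-but-2-ene, n-BuLi/KOt-Bu and the Ipc2BOMe antipode that leads to the (1R,2S) product, with NaOH/H2O2 work-up.
  - 9-BBN, then H2O2/NaOH, gives (1R,2S)-2-methyl-1-(3,4,5-trimethoxyphenyl)butane-1,4-diol F2.
  - TEMPO/PhI(OAc)2 closes it to cis-(4S,5R)-4-methyl-5-(3,4,5-trimethoxyphenyl)dihydrofuran-2(3H)-one F3.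
  - LDA and allyl bromide give (3S,4S,5R)-3-allyl-4-methyl-5-(3,4,5-trimethoxyphenyl)dihydrofuran-2(3H)-one F4, with allyl anti to Me and Ar.
  - A second LDA deprotonation and Michael addition to 15 bring C4 in anti to Me and Ar. This pushes the allyl group onto the crowded face and gives the quaternary keto lactone F5.
  - KOt-Bu closes the methyl ketone enolate onto the lactone carbonyl (Dieckmann-type), and mild acid dehydrates the hemiketal to 20.

**Step 8.**
- Acid can ionise the benzylic C2–O bond of the product and drain it to the 2,3-trans isomer.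
- Compound 19 can aromatise by allyl migration to C7 if it warms.
- Fallback: it sets out from 19 and comes back at 20.
  - Cold 1 M HCl/THF hydrates the aryl enol ether, with protonation again anti to allyl, to give the triketone F6.
  - L-Selectride (2.2 equiv; the first equivalent masks the 1,3-dione as its enolate) reduces the aryl ketone under Felkin–Anh control to the anti (1S)-benzylic alcohol F7.
  - Mitsunobu closure (PPh3, DIAD) through the acidic enol oxygen at C7a inverts the benzylic carbon and gives the 2,3-cis ring of 20 without any cationic intermediate.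

**Step 9.**
- The target carries a pseudo-axial OMe that is 1,3-diaxial to the allyl group, so it is probably the less stable C5 epimer.
- Modest facial selectivity, or equilibration during work-up, would erode it.
- Fallback: it sets out from 20 and comes back at 22.
  - TMSOTf/Et3N gives the isolable trimethylsilyl dienol ether F8.
  - F8 is protonated under reagent control with a Lewis-acid-assisted chiral Brønsted acid (BINOL·SnCl4 catalyst, 2,6-dimethylphenol as the stoichiometric proton source), using the antipode matched to the substrate bias.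

Further compounds
F1 | step 7 | (1R,2S)-2-methyl-1-(3,4,5-trimethoxyphenyl)but-3-en-1-ol | O[C@@H](c1cc(OC)c(OC)c(OC)c1)[C@H](C=C)C
F2 | step 7 | (1R,2S)-2-methyl-1-(3,4,5-trimethoxyphenyl)butane-1,4-diol | O[C@@H](c1cc(OC)c(OC)c(OC)c1)[C@H](CCO)C
F3 | step 7 | (4S,5R)-4-methyl-5-(3,4,5-trimethoxyphenyl)dihydrofuran-2(3H)-one | O=C1O[C@@H](c2cc(OC)c(OC)c(OC)c2)[C@@H](C)C1
F4 | step 7 | (3S,4S,5R)-3-allyl-4-methyl-5-(3,4,5-trimethoxyphenyl)dihydrofuran-2(3H)-one | O=C1O[C@@H](c2cc(OC)c(OC)c(OC)c2)[C@@H](C)[C@@H]1CC=C
F5 | step 7 | 3-allyl-3-(2-methoxy-3-oxobutyl)-4-methyl-5-(3,4,5-trimethoxyphenyl)dihydrofuran-2(3H)-one, allyl cis to Me and Ar, side-chain OMe centre unassigned | O=C1O[C@@H](c2cc(OC)c(OC)c(OC)c2)[C@@H](C)[C@]1(CC=C)CC(OC)C(C)=O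
F6 | step 8 | 4-allyl-6-methoxy-4-[1-oxo-1-(3,4,5-trimethoxyphenyl)propan-2-yl]cyclohexane-1,3-dione, configuration at C3 and C3a as in 20 | C=CC[C@]1(CC(OC)C(=O)CC1=O)[C@H](C)C(=O)c1cc(OC)c(OC)c(OC)c1
F7 | step 8 | 4-allyl-4-[(1S)-1-hydroxy-1-(3,4,5-trimethoxyphenyl)propan-2-yl]-6-methoxycyclohexane-1,3-dione (anti alcohol) | C=CC[C@]1(CC(OC)C(=O)CC1=O)[C@H](C)[C@H](O)c1cc(OC)c(OC)c(OC)c1
F8 | step 9 | trimethylsilyl C5–C6 dienol ether of 20 | C=CC[C@@]12CC(OC)=C(O[Si](C)(C)C)C=C1O[C@@H](c1cc(OC)c(OC)c(OC)c1)[C@H]2C
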